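**Strategy.** Ring A is the mono-methyl ether of a mirror-symmetric resorcinol: C1 (OMe) and C3 (OH) flank C2–H, and C4 and C6 carry identical 4-hydroxybenzyl groups beside the C5 ethano bridge, so it is built as a cyclohexane-1,3-dione. One Michael–Claisen annulation of a benzylmalonate with an α-benzyl methyl enone already holding ring B forges C4–C5 and C2–C3 and closes the ring. After decarboxylation both carbonyls are equivalent, so enol ether formation on either oxygen, then dehydrogenation, gives the single anisole. The enone comes from a Horner–Wadsworth–Emmons reaction of an α-benzylated ketophosphonate with the ring B 3-arylpropanal; phenols travel as benzyl ethers.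

Key step: step 8

Remark: the target has no stereocentre, so the cyclohexane intermediates 15–20 are carried as diastereomer (and keto–enol) mixtures that all converge when ring A is aromatized; their SMILES are written without configuration.

**Step 1**
Reactants: 1 3,5-dibromophenol
Product: 2 1-(benzyloxy)-3,5-dibromobenzene
Conditions: BnBr, K2CO3, DMF, rt
Reagents that add atoms: benzyl bromide, BrCc1ccccc1
Why: Williamson etherification of the acidic phenol with a reactive benzylic bromide should be clean, and the two aryl bromides are inert to carbonate.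

**Step 2**
Reactants: 2 1-(benzyloxy)-3,5-dibromobenzene; 3 4-(benzyloxy)benzaldehyde
Product: 5 [3-(benzyloxy)-5-bromophenyl][4-(benzyloxy)phenyl]methanol (racemic), via aryllithium 4 (not isolated)
Conditions: n-BuLi (1.0 equiv), Et2O, −78 °C; then 3 in THF, −78 → 0 °C; then H2O
Reagents that add atoms: none
Why: Bromine–lithium exchange with one equivalent of n-BuLi should stop at the mono-lithio arene, since a second exchange would build a dianion, and 1,2-addition to the aldehyde gives the carbinol as a racemate whose stereocentre is removed in step 3.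

**Step 3**
Reactants: 5 [3-(benzyloxy)-5-bromophenyl][4-(benzyloxy)phenyl]methanol
Product: 6 1-(benzyloxy)-3-bromo-5-[4-(benzyloxy)benzyl]benzene
Conditions: Et3SiH, CF3CO2H, CH2Cl2, 0 °C → rt
Reagents that add atoms: none
Why: Ionic hydrogenation should work because the acid ionizes the doubly benzylic alcohol to a cation stabilized by the para-benzyloxy ring, which the silane reduces by hydride transfer while aryl bromide and benzyl ethers stay intact.

**Step 4**
Reactants: 6 1-(benzyloxy)-3-bromo-5-[4-(benzyloxy)benzyl]benzene; 7 allyl alcohol (prop-2-en-1-ol)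
Product: 8 3-{3-(benzyloxy)-5-[4-(benzyloxy)benzyl]phenyl}propanal
Conditions: Pd(OAc)2 (5 mol %), n-Bu4NCl, NaHCO3, DMF, 80 °C
Reagents that add atoms: none
Why: In this Heck reaction the arylpalladium species (zerovalent palladium forms in situ from Pd(OAc)2) adds to the terminal alkene carbon, and β-hydride elimination toward the carbinol carbon followed by tautomerization should deliver the saturated aldehyde directly.

**Step 5**
Reactants: 9 diethyl (2-oxopropyl)phosphonate; 10 4-(benzyloxy)benzyl chloride
Product: 11 diethyl {1-[4-(benzyloxy)phenyl]-3-oxobutan-2-yl}phosphonate (racemic)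
Conditions: NaH, THF/DMF, 0 °C; then 10, NaI (cat.), rt → 50 °C
Reagents that add atoms: none
Why: C-alkylation of the sodium salt of a β-ketophosphonate by a reactive benzylic chloride is standard enolate alkylation, a slight excess of 9 limits double alkylation, and the new stereocentre is lost in the olefination.

**Step 6**
Reactants: 8 3-{3-(benzyloxy)-5-[4-(benzyloxy)benzyl]phenyl}propanal; 11 diethyl {1-[4-(benzyloxy)phenyl]-3-oxobutan-2-yl}phosphonate
Product: 12 (E)-3-[4-(benzyloxy)benzyl]-6-{3-(benzyloxy)-5-[4-(benzyloxy)benzyl]phenyl}hex-3-en-2-one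
Conditions: Ba(OH)2 (activated), THF; then 8, THF/H2O (40:1), rt
Reagents that add atoms: none
Why: Horner–Wadsworth–Emmons olefination with an α-substituted β-ketophosphonate places the benzyl group on the α-carbon without any regiochemical question, the mild barium base spares the enolizable aldehyde, and the E isomer (acetyl trans to the chain) should dominate, although either geometry would serve because the alkene is consumed in step 8.

**Step 7**
Reactants: 13 dimethyl malonate; 10 4-(benzyloxy)benzyl chloride
Product: 14 dimethyl 2-[4-(benzyloxy)benzyl]malonate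
Conditions: 13 (2.5 equiv), NaH, THF/DMF, 0 °C; then 10, rt
Reagents that add atoms: none
Why: Malonic ester alkylation in an aprotic medium avoids solvolysis of the ionizable para-alkoxybenzyl chloride, and the excess of malonate suppresses the dialkylated product.

**Step 8**
Reactants: 12 (E)-3-[4-(benzyloxy)benzyl]-6-{3-(benzyloxy)-5-[4-(benzyloxy)benzyl]phenyl}hex-3-en-2-one; 14 dimethyl 2-[4-(benzyloxy)benzyl]malonate
Product: 16 methyl 1,5-bis[4-(benzyloxy)benzyl]-6-(2-{3-(benzyloxy)-5-[4-(benzyloxy)benzyl]phenyl}ethyl)-2,4-dioxocyclohexane-1-carboxylate (diastereomer mixture), via Michael adduct 15 (not isolated)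
Conditions: 14 (1.3 equiv), NaOMe (1.5 equiv), MeOH/THF, reflux; then aq. HCl, 0 °C
Reagents that add atoms: none
Why: Methoxide turns 14 into a soft tertiary carbanion that adds in the 1,4-sense to the β-carbon of 12 (the C4–C5 bond of ring A) to give keto diester 15. Proton exchange then produces the enolate on the methyl side of the ketone, which attacks one of the geminal esters in a 6-(enolendo)-exo-trig Claisen closure, forming C2–C3 and the only new ring. The closest known reaction type is the Michael–Claisen annulation of enones with malonates that gives 5-substituted cyclohexane-1,3-diones. Three sp3 centres (C1, C5 and C6 of 16) arise as an uncontrolled, equilibrating mixture and need no control because all become sp2 carbons of ring A. The step needs conjugate rather than carbonyl addition and closure through the methyl enolate: the stabilized carbanion adds to C=O only reversibly, only the methyl-derived enolate reaches an ester through a six-membered transition state, and irreversible deprotonation of the acidic 1,3-dione between C2 and C4 pulls the crowded, reversible Michael equilibrium forward.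

**Step 9**
Reactants: 16 methyl 1,5-bis[4-(benzyloxy)benzyl]-6-(2-{3-(benzyloxy)-5-[4-(benzyloxy)benzyl]phenyl}ethyl)-2,4-dioxocyclohexane-1-carboxylate
Product: 18 4,6-bis[4-(benzyloxy)benzyl]-5-(2-{3-(benzyloxy)-5-[4-(benzyloxy)benzyl]phenyl}ethyl)cyclohexane-1,3-dione (diastereomer mixture), via keto acid 17 (not isolated)
Conditions: NaOH (2 M aq.), 1,4-dioxane/MeOH, 90 °C; then HCl to pH 1, 60 °C
Reagents that add atoms: none
Why: Saponification proceeds on the dione enolate, which shields the ring from retro-Claisen cleavage, and the β-keto acid released on acidification should lose CO2 on warming through the usual six-membered transition state to leave the constitutionally symmetric dione.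

**Step 10**
Reactants: 18 4,6-bis[4-(benzyloxy)benzyl]-5-(2-{3-(benzyloxy)-5-[4-(benzyloxy)benzyl]phenyl}ethyl)cyclohexane-1,3-dione
Product: 19 4,6-bis[4-(benzyloxy)benzyl]-5-(2-{3-(benzyloxy)-5-[4-(benzyloxy)benzyl]phenyl}ethyl)-3-methoxycyclohex-2-en-1-one (diastereomer mixture)
Conditions: MeOH, TsOH·H2O (cat.), toluene, 3 Å molecular sieves, reflux
Reagents that add atoms: methanol, CO
Why: Acid-catalysed enol etherification of a cyclic 1,3-dione (a vinylogous Fischer esterification) should give the vinylogous ester, and because C4 and C6 carry the same group, methylation at either oxygen gives the same constitution.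

**Step 11**
Reactants: 19 4,6-bis[4-(benzyloxy)benzyl]-5-(2-{3-(benzyloxy)-5-[4-(benzyloxy)benzyl]phenyl}ethyl)-3-methoxycyclohex-2-en-1-one
Product: 22 2,4-bis[4-(benzyloxy)benzyl]-3-(2-{3-(benzyloxy)-5-[4-(benzyloxy)benzyl]phenyl}ethyl)-5-methoxyphenol, via selenide 20 (not isolated), via dienone 21 (not isolated)
Conditions: LiN(i-Pr)2 (1.1 equiv), THF, −78 °C; PhSeCl, −78 °C; then 30 % H2O2, pyridine, CH2Cl2, 0 °C → rt
Reagents that add atoms: none
Why: Kinetic deprotonation of a 3-alkoxyenone occurs at the α'-carbon (C6), selenenylation of that enolate followed by oxidation at selenium and syn-elimination (selenoxide elimination) gives the cross-conjugated dienone, and its C4–H tautomerizes at once to the phenol with aromatization as the driving force.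

**Step 12**
Reactants: 22 2,4-bis[4-(benzyloxy)benzyl]-3-(2-{3-(benzyloxy)-5-[4-(benzyloxy)benzyl]phenyl}ethyl)-5-methoxyphenol
Product: 23 2,4-bis(4-hydroxybenzyl)-3-{2-[3-hydroxy-5-(4-hydroxybenzyl)phenyl]ethyl}-5-methoxyphenol (CNP0204120.0)
Conditions: H2 (1 atm), Pd/C (10 %), EtOAc/MeOH, rt
Reagents that add atoms: none
Why: Catalytic hydrogenolysis should cleave the four benzyl aryl ethers, whereas the diarylmethane C–C bonds, the aryl methyl ether and the arenes are inert at ambient pressure and temperature.

**Compound list**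
1 | 3,5-dibromophenol | Oc1cc(Br)cc(Br)c1 | starting material
2 | 1-(benzyloxy)-3,5-dibromobenzene | Brc1cc(Br)cc(OCc2ccccc2)c1 | intermediate
3 | 4-(benzyloxy)benzaldehyde | O=Cc1ccc(OCc2ccccc2)cc1 | starting material
4 | [3-(benzyloxy)-5-bromophenyl]lithium (not isolated) | [Li]c1cc(Br)cc(OCc2ccccc2)c1 | intermediate
5 | [3-(benzyloxy)-5-bromophenyl][4-(benzyloxy)phenyl]methanol (racemic) | OC(c1ccc(OCc2ccccc2)cc1)c1cc(Br)cc(OCc2ccccc2)c1 | intermediate
6 | 1-(benzyloxy)-3-bromo-5-[4-(benzyloxy)benzyl]benzene | Brc1cc(Cc2ccc(OCc3ccccc3)cc2)cc(OCc2ccccc2)c1 | intermediate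
7 | allyl alcohol (prop-2-en-1-ol) | C=CCO | starting material
8 | 3-{3-(benzyloxy)-5-[4-(benzyloxy)benzyl]phenyl}propanal | O=CCCc1cc(OCc2ccccc2)cc(Cc2ccc(OCc3ccccc3)cc2)c1 | intermediate
9 | diethyl (2-oxopropyl)phosphonate | CCOP(=O)(CC(C)=O)OCC | starting material
10 | 4-(benzyloxy)benzyl chloride | ClCc1ccc(OCc2ccccc2)cc1 | starting material
11 | diethyl {1-[4-(benzyloxy)phenyl]-3-oxobutan-2-yl}phosphonate (racemic) | CCOP(=O)(OCC)C(Cc1ccc(OCc2ccccc2)cc1)C(C)=O | intermediate
12 | (E)-3-[4-(benzyloxy)benzyl]-6-{3-(benzyloxy)-5-[4-(benzyloxy)benzyl]phenyl}hex-3-en-2-one | CC(=O)/C(Cc1ccc(OCc2ccccc2)cc1)=C/CCc1cc(OCc2ccccc2)cc(Cc2ccc(OCc3ccccc3)cc2)c1 | intermediate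
13 | dimethyl malonate | COC(=O)CC(=O)OC | starting material
14 | dimethyl 2-[4-(benzyloxy)benzyl]malonate | COC(=O)C(Cc1ccc(OCc2ccccc2)cc1)C(=O)OC | intermediate
15 | dimethyl 2-[4-(benzyloxy)benzyl]-2-(1-{3-(benzyloxy)-5-[4-(benzyloxy)benzyl]phenyl}-4-[4-(benzyloxy)benzyl]-5-oxohexan-3-yl)malonate (diastereomer mixture, not isolated) | COC(=O)C(Cc1ccc(OCc2ccccc2)cc1)(C(=O)OC)C(CCc1cc(OCc2ccccc2)cc(Cc2ccc(OCc3ccccc3)cc2)c1)C(Cc1ccc(OCc2ccccc2)cc1)C(C)=O | intermediate
16 | methyl 1,5-bis[4-(benzyloxy)benzyl]-6-(2-{3-(benzyloxy)-5-[4-(benzyloxy)benzyl]phenyl}ethyl)-2,4-dioxocyclohexane-1-carboxylate (diastereomer mixture) | COC(=O)C1(Cc2ccc(OCc3ccccc3)cc2)C(=O)CC(=O)C(Cc2ccc(OCc3ccccc3)cc2)C1CCc1cc(OCc2ccccc2)cc(Cc2ccc(OCc3ccccc3)cc2)c1 | intermediate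
17 | 1,5-bis[4-(benzyloxy)benzyl]-6-(2-{3-(benzyloxy)-5-[4-(benzyloxy)benzyl]phenyl}ethyl)-2,4-dioxocyclohexane-1-carboxylic acid (diastereomer mixture, not isolated) | OC(=O)C1(Cc2ccc(OCc3ccccc3)cc2)C(=O)CC(=O)C(Cc2ccc(OCc3ccccc3)cc2)C1CCc1cc(OCc2ccccc2)cc(Cc2ccc(OCc3ccccc3)cc2)c1 | intermediate
18 | 4,6-bis[4-(benzyloxy)benzyl]-5-(2-{3-(benzyloxy)-5-[4-(benzyloxy)benzyl]phenyl}ethyl)cyclohexane-1,3-dione (diastereomer mixture) | O=C1CC(=O)C(Cc2ccc(OCc3ccccc3)cc2)C(CCc2cc(OCc3ccccc3)cc(Cc3ccc(OCc4ccccc4)cc3)c2)C1Cc1ccc(OCc2ccccc2)cc1 | intermediate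
19 | 4,6-bis[4-(benzyloxy)benzyl]-5-(2-{3-(benzyloxy)-5-[4-(benzyloxy)benzyl]phenyl}ethyl)-3-methoxycyclohex-2-en-1-one (diastereomer mixture) | COC1=CC(=O)C(Cc2ccc(OCc3ccccc3)cc2)C(CCc2cc(OCc3ccccc3)cc(Cc3ccc(OCc4ccccc4)cc3)c2)C1Cc1ccc(OCc2ccccc2)cc1 | intermediate
20 | 4,6-bis[4-(benzyloxy)benzyl]-5-(2-{3-(benzyloxy)-5-[4-(benzyloxy)benzyl]phenyl}ethyl)-3-methoxy-6-(phenylselanyl)cyclohex-2-en-1-one (diastereomer mixture, not isolated) | COC1=CC(=O)C([Se]c2ccccc2)(Cc2ccc(OCc3ccccc3)cc2)C(CCc2cc(OCc3ccccc3)cc(Cc3ccc(OCc4ccccc4)cc3)c2)C1Cc1ccc(OCc2ccccc2)cc1 | intermediate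
21 | 4,6-bis[4-(benzyloxy)benzyl]-5-(2-{3-(benzyloxy)-5-[4-(benzyloxy)benzyl]phenyl}ethyl)-3-methoxycyclohexa-2,5-dien-1-one (racemic, not isolated) | COC1=CC(=O)C(Cc2ccc(OCc3ccccc3)cc2)=C(CCc2cc(OCc3ccccc3)cc(Cc3ccc(OCc4ccccc4)cc3)c2)C1Cc1ccc(OCc2ccccc2)cc1 | intermediate
22 | 2,4-bis[4-(benzyloxy)benzyl]-3-(2-{3-(benzyloxy)-5-[4-(benzyloxy)benzyl]phenyl}ethyl)-5-methoxyphenol | COc1cc(O)c(Cc2ccc(OCc3ccccc3)cc2)c(CCc2cc(OCc3ccccc3)cc(Cc3ccc(OCc4ccccc4)cc3)c2)c1Cc1ccc(OCc2ccccc2)cc1 | intermediate
23 | 2,4-bis(4-hydroxybenzyl)-3-{2-[3-hydroxy-5-(4-hydroxybenzyl)phenyl]ethyl}-5-methoxyphenol (CNP0204120.0) | COc1cc(O)c(Cc2ccc(O)cc2)c(CCc2cc(O)cc(Cc3ccc(O)cc3)c2)c1Cc1ccc(O)cc1 | target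

**Step count.** Total: 12 steps. Longest linear sequence: 10 steps (steps 1–4, 6, 8–12).

**Steps most likely to fail**

Step 8. The conjugate addition may stall because the equilibrium between the congested adduct (a quaternary carbon next to a tertiary one) and its components lies on the side of 12 and 14, while 12 is slowly lost to base-induced deconjugation and self-condensation. The fallback sets out from enone 12 and returns at 16. Enone 12 is annulated with unsubstituted dimethyl malonate 13 (NaOMe, MeOH/THF, reflux), the standard form of this reaction in which a less hindered carbanion attacks. This gives methyl 5-[4-(benzyloxy)benzyl]-6-(2-{3-(benzyloxy)-5-[4-(benzyloxy)benzyl]phenyl}ethyl)-2,4-dioxocyclohexane-1-carboxylate F1. The missing benzyl group is then introduced at C1 by alkylating the dianion of F1 (2.2 equiv LiN(i-Pr)2, THF, −78 → 0 °C, the second deprotonation taking the hydrogen α to the ester) with chloride 10. This is the γ-alkylation of a β-dicarbonyl dianion and should give 16.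

Step 11. Deprotonation at the crowded tertiary C6–H may be incomplete or divert to the γ-position, and the syn-elimination may run toward the exocyclic benzylic hydrogens and leave an isomer that aromatizes only slowly. The fallback sets out from dione 18 and returns at 22, replacing steps 10 and 11. Dione 18 is heated with I2 in MeOH at reflux, a known oxidative aromatization of cyclohexane-1,3-diones to resorcinol methyl ethers that needs no enolate at the hindered carbon. It proceeds by in situ enol ether formation, α-iodination, loss of HI and tautomerization. No new compound arises on this path (F0).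

Step 4. Arylation at the internal alkene carbon or β-hydride elimination away from the carbinol carbon would give branched or allylic by-products, and the aldehyde may self-condense under base as it forms at 80 °C. The fallback sets out from bromide 6 and returns at aldehyde 8. Bromide 6 undergoes Negishi coupling with commercial [2-(1,3-dioxolan-2-yl)ethyl]zinc bromide (Pd(PPh3)4, THF, 60 °C) to give 2-(2-{3-(benzyloxy)-5-[4-(benzyloxy)benzyl]phenyl}ethyl)-1,3-dioxolane F2. Acetal hydrolysis (aq. HCl, THF, rt) then releases 8.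

**Further compounds**
F1 | step 8 | methyl 5-[4-(benzyloxy)benzyl]-6-(2-{3-(benzyloxy)-5-[4-(benzyloxy)benzyl]phenyl}ethyl)-2,4-dioxocyclohexane-1-carboxylate | COC(=O)C1C(=O)CC(=O)C(Cc2ccc(OCc3ccccc3)cc2)C1CCc1cc(OCc2ccccc2)cc(Cc2ccc(OCc3ccccc3)cc2)c1
F0 | step 11 | none | none
F2 | step 4 | 2-(2-{3-(benzyloxy)-5-[4-(benzyloxy)benzyl]phenyl}ethyl)-1,3-dioxolane | C1COC(CCc2cc(OCc3ccccc3)cc(Cc3ccc(OCc4ccccc4)cc3)c2)O1
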